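**Retrosynthetic overview**
- **Feature:** in the benzo ring, C6, C7 and C8 carry Br, Br and OMe side by side, and C8 is bonded to C8a next to N1. C7 with its bromine can be excised as a one-carbon CBr unit. This shrinks the benzo ring to a cyclopentene fused to the pyridine ring (C8 = silyl enol ether carbon, C6 = vinyl bromide carbon, C5 = CH2).
- **Disconnections:** 4-pyridone/acid to the 4-methoxy ester, and 8-OMe to 8-OH. C6–C7 and C7–C8 by dibromocarbene addition and ring expansion. Enol ether to bromoketone to ketone. The C8–C(alpha) bond by Dieckmann condensation. C4a–C5 by Heck coupling at C3 of an iodinated chelidamic diester.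
- **Ring order:** the pyridine ring is bought with chelidamic acid, which brings N1, C2 with its carboxyl, C3, C4 with its oxygen, C4a, C8a and C8. The five-membered carbocycle is made second and the six-membered benzo ring last.
- **Design choices:** the electron-poor pyridine is iodinated by deprotonation, not electrophilically. tert-Butyl acrylate is used so that only the beta-keto ester is lost. The carbene is stored as PhHgCBr3, made from bromoform in a separate flask, so the acidic C5 methylene and the methyl ester never meet alkoxide.

Key step: step 11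

Assumption: the target is handled as the drawn 4-oxo-1H tautomer, the stable form of such quinoline-2-carboxylic acids. It has no stereocentre, so racemic intermediates are of no consequence.

Step 1
Reactants: 1 chelidamic acid (4-hydroxypyridine-2,6-dicarboxylic acid)
Product: 2 dimethyl 4-hydroxypyridine-2,6-dicarboxylate
Conditions: MeOH, H2SO4 (cat.), reflux
Reagents that add atoms: methanol, CO
Why: Fischer esterification of both carboxyl groups, driven by the large excess of methanol.

Step 2
Reactants: 2 dimethyl 4-hydroxypyridine-2,6-dicarboxylate
Product: 3 dimethyl 4-methoxypyridine-2,6-dicarboxylate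
Conditions: MeI, K2CO3, DMF, rt
Reagents that add atoms: iodomethane, CI
Why: Williamson-type alkylation of the pyridinolate, which should take place at oxygen because the ring nitrogen is flanked by two esters and is hindered and electron-poor.

Step 3
Reactants: 3 dimethyl 4-methoxypyridine-2,6-dicarboxylate
Product: 5 dimethyl 3-iodo-4-methoxypyridine-2,6-dicarboxylate, via arylmagnesium chloride 4 (not isolated)
Conditions: TMPMgCl·LiCl (1.1 equiv), THF, −40 °C; then I2, −40 °C to rt
Reagents that add atoms: iodine, II; TMPMgCl·LiCl, CC1(C)CCCC(C)(C)N1[Mg]Cl.[Li+].[Cl-] (supplies the MgCl of 4 only)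
Why: Directed ortho-metalation, chosen because electrophilic iodination of this doubly ester-deactivated pyridine is not realistic, whereas the C3–H between ester and methoxy group is the most acidic and doubly coordinated site, the hindered magnesium amide spares esters at low temperature, C3 and C5 are equivalent by symmetry, and iodine traps carbanion 4.

Step 4
Reactants: 5 dimethyl 3-iodo-4-methoxypyridine-2,6-dicarboxylate; 6 tert-butyl acrylate
Product: 7 dimethyl 3-[(E)-3-tert-butoxy-3-oxoprop-1-en-1-yl]-4-methoxypyridine-2,6-dicarboxylate
Conditions: Pd(OAc)2 (5 mol %), n-Bu4NCl, NaHCO3, DMF, 80 °C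
Reagents that add atoms: tert-butyl acrylate (6), C=CC(=O)OC(C)(C)C
Why: Mizoroki–Heck reaction in which the electron-poor C–I bond should add readily to zerovalent palladium, the ligand-free phase-transfer conditions suit aryl iodides with two ortho substituents, and syn insertion with syn beta-hydride elimination gives the E alkene, whose geometry is erased in step 5.

Step 5
Reactants: 7 dimethyl 3-[(E)-3-tert-butoxy-3-oxoprop-1-en-1-yl]-4-methoxypyridine-2,6-dicarboxylate
Product: 8 dimethyl 3-(3-tert-butoxy-3-oxopropyl)-4-methoxypyridine-2,6-dicarboxylate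
Conditions: H2 (1 atm), Pd/C (10 wt %), EtOAc, rt
Reagents that add atoms: none
Why: Heterogeneous catalytic hydrogenation of a conjugated alkene, under which the pyridine ring, the esters and the ether are left alone.

Step 6
Reactants: 8 dimethyl 3-(3-tert-butoxy-3-oxopropyl)-4-methoxypyridine-2,6-dicarboxylate
Product: 9 6-tert-butyl 2-methyl 4-methoxy-7-oxo-6,7-dihydro-5H-cyclopenta[b]pyridine-2,6-dicarboxylate (racemic)
Conditions: LiN(SiMe3)2 (2.2 equiv), THF, −78 to 0 °C; then 1 M HCl
Reagents that add atoms: none
Why: Dieckmann condensation in which the tert-butyl ester enolate can reach only the neighbouring methyl ester (5-exo-trig), the second equivalent of base stores the product as its stabilised enolate, the non-nucleophilic amide avoids ester exchange, and the new C6 centre is racemic, labile and removed in step 7.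

Step 7
Reactants: 9 6-tert-butyl 2-methyl 4-methoxy-7-oxo-6,7-dihydro-5H-cyclopenta[b]pyridine-2,6-dicarboxylate
Product: 11 methyl 4-methoxy-7-oxo-6,7-dihydro-5H-cyclopenta[b]pyridine-2-carboxylate, via beta-keto acid 10 (not isolated)
Conditions: TFA, CH2Cl2, rt; concentrate; toluene, 90 °C
Reagents that add atoms: none
Why: Acidolysis of the tert-butyl ester followed by thermal decarboxylation of the beta-keto acid through a six-membered transition state, while the methyl ester and the 4-methyl ether are inert to TFA, which is the reason for using tert-butyl rather than methyl acrylate.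

Step 8
Reactants: 11 methyl 4-methoxy-7-oxo-6,7-dihydro-5H-cyclopenta[b]pyridine-2-carboxylate
Product: 12 methyl 6-bromo-4-methoxy-7-oxo-6,7-dihydro-5H-cyclopenta[b]pyridine-2-carboxylate (racemic)
Conditions: Br2 (1.0 equiv), HBr (cat.), AcOH, rt
Reagents that add atoms: bromine, BrBr
Why: Acid-catalysed alpha-bromination of a ketone through its enol, where C6 is the only enolisable position, the first bromine slows a second enolisation so that one equivalent should stop at the monobromide, and the new C6 centre is racemic and becomes sp2 in step 9.

Step 9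
Reactants: 12 methyl 6-bromo-4-methoxy-7-oxo-6,7-dihydro-5H-cyclopenta[b]pyridine-2-carboxylate
Product: 13 methyl 6-bromo-7-(tert-butyldimethylsilyloxy)-4-methoxy-5H-cyclopenta[b]pyridine-2-carboxylate
Conditions: TBSOTf (1.3 equiv), Et3N (2 equiv), CH2Cl2, 0 °C; filtration through Et3N-deactivated silica
Reagents that add atoms: tert-butyldimethylsilyl triflate, CC(C)(C)[Si](C)(C)OS(=O)(=O)C(F)(F)F
Why: Soft enolisation with O-silylation, in which silylation of the carbonyl oxygen makes the bromine-acidified C6–H easy for Et3N to remove at 0 °C, faster than loss of HBr towards C5, and only one enol ether regioisomer is possible.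

Step 10
Reactants: 14 bromoform; 15 chloro(phenyl)mercury, PhHgCl
Product: 16 phenyl(tribromomethyl)mercury, PhHgCBr3
Conditions: KOt-Bu (1.1 equiv), benzene, 0–10 °C
Reagents that add atoms: bromoform (14), BrC(Br)Br
Why: Known deprotonation–mercuration route to aryl(trihalomethyl)mercurials, in which the tribromomethyl anion displaces chloride at mercury faster than it sheds bromide at this temperature and so stores the carbene in a neutral, weighable form.

Step 11
Reactants: 13 methyl 6-bromo-7-(tert-butyldimethylsilyloxy)-4-methoxy-5H-cyclopenta[b]pyridine-2-carboxylate; 16 phenyl(tribromomethyl)mercury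
Product: 19 methyl 6,7-dibromo-8-hydroxy-4-methoxyquinoline-2-carboxylate, via tribromocyclopropane 17 (not isolated), via aryl silyl ether 18 (not isolated)
Conditions: PhHgCBr3 (2.5 equiv, in portions), 2,6-di-tert-butyl-4-methylpyridine (1.5 equiv), benzene, 80 °C; filter off PhHgBr; then n-Bu4NF, AcOH, THF, 0 °C
Reagents that add atoms: phenyl(tribromomethyl)mercury (16), BrC(Br)(Br)[Hg]c1ccccc1
Why: Proposed new method: thermal alpha-elimination of PhHgBr from 16 releases free dibromocarbene without any base, and this electrophilic singlet carbene should add in a concerted [2+1] manner to the C6=C7 double bond of 13 (cyclopenta[b]pyridine numbering), the only pi bond raised in energy by an oxygen lone pair, to give the cis-fused tribromocyclopropane 17. In 17 the strain of the bicyclo[3.1.0] frame and the silyloxy donor drive a disrotatory two-electron electrocyclic opening with loss of one bromide from the CBr2 carbon and cleavage of the old C6–C7 bond, so the benzo ring is closed not by an end-to-end cyclisation but by one-carbon expansion of the five-membered carbocycle, the carbene carbon becoming quinoline C7 bonded to quinoline C6 (old C6) and C8 (old C7). The hindered pyridine base takes one proton from the former C5 methylene of the silyloxyallyl cation, which aromatises the ring to 18, and buffered fluoride then frees the phenol. The closest known reaction is the dihalocarbene ring expansion of 1-indanone silyl enol ethers to 2-halo-1-naphthols; new here are the bromine on the enol carbon and the fused pyridine, both of which lower the nucleophilicity of the alkene, which is why a transfer reagent known to cyclopropanate halogenated and base-sensitive alkenes is used. The two stereocentres of 17 are cis by the constraint of the ring fusion, form as a racemate and vanish on aromatisation. The step needs carbene attack at the alkene rather than at N1 and carbene transfer without deprotonation of the acidic C5 methylene: N1 is electron-poor and flanked by the ester and the ring fusion, and the alkoxide that turns bromoform into the carbene source was consumed in step 10, so 13 and its methyl ester never meet it.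

Step 12
Reactants: 19 methyl 6,7-dibromo-8-hydroxy-4-methoxyquinoline-2-carboxylate
Product: 20 methyl 6,7-dibromo-4,8-dimethoxyquinoline-2-carboxylate
Conditions: MeI, K2CO3, DMF, rt
Reagents that add atoms: iodomethane, CI
Why: Williamson ether synthesis on the acidic 8-quinolinol, with N1 shielded by the C2 ester and the C8 oxygen so that alkylation should occur at oxygen.

Step 13
Reactants: 20 methyl 6,7-dibromo-4,8-dimethoxyquinoline-2-carboxylate
Product: 21 6,7-dibromo-8-methoxy-4-oxo-1,4-dihydroquinoline-2-carboxylic acid (target)
Conditions: 6 M aq. HCl/AcOH (1:1), reflux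
Reagents that add atoms: water, O
Why: Acid hydrolysis in which the N-protonated 4-methoxyquinoline acts as a vinylogous imidate that adds water at C4 and expels methanol (addition–elimination) while the ester undergoes ordinary acyl-oxygen cleavage, whereas the 8-methoxy group is a plain aryl methyl ether with no such pathway and withstands aqueous HCl.

**Compound list**
1 | chelidamic acid | O=C(O)c1cc(O)cc(C(=O)O)n1 | starting material
2 | dimethyl 4-hydroxypyridine-2,6-dicarboxylate | COC(=O)c1cc(O)cc(C(=O)OC)n1 | intermediate
3 | dimethyl 4-methoxypyridine-2,6-dicarboxylate | COC(=O)c1cc(OC)cc(C(=O)OC)n1 | intermediate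
4 | [4-methoxy-2,6-bis(methoxycarbonyl)pyridin-3-yl]magnesium chloride (LiCl complex, not isolated) | COC(=O)c1cc(OC)c([Mg]Cl)c(C(=O)OC)n1 | intermediate
5 | dimethyl 3-iodo-4-methoxypyridine-2,6-dicarboxylate | COC(=O)c1cc(OC)c(I)c(C(=O)OC)n1 | intermediate
6 | tert-butyl acrylate | C=CC(=O)OC(C)(C)C | starting material
7 | dimethyl 3-[(E)-3-tert-butoxy-3-oxoprop-1-en-1-yl]-4-methoxypyridine-2,6-dicarboxylate | COC(=O)c1cc(OC)c(/C=C/C(=O)OC(C)(C)C)c(C(=O)OC)n1 | intermediate
8 | dimethyl 3-(3-tert-butoxy-3-oxopropyl)-4-methoxypyridine-2,6-dicarboxylate | COC(=O)c1cc(OC)c(CCC(=O)OC(C)(C)C)c(C(=O)OC)n1 | intermediate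
9 | 6-tert-butyl 2-methyl 4-methoxy-7-oxo-6,7-dihydro-5H-cyclopenta[b]pyridine-2,6-dicarboxylate (racemic, labile centre) | COC(=O)c1cc(OC)c2c(n1)C(=O)C(C(=O)OC(C)(C)C)C2 | intermediate
10 | 4-methoxy-2-(methoxycarbonyl)-7-oxo-6,7-dihydro-5H-cyclopenta[b]pyridine-6-carboxylic acid (racemic, not isolated) | COC(=O)c1cc(OC)c2c(n1)C(=O)C(C(=O)O)C2 | intermediate
11 | methyl 4-methoxy-7-oxo-6,7-dihydro-5H-cyclopenta[b]pyridine-2-carboxylate | COC(=O)c1cc(OC)c2c(n1)C(=O)CC2 | intermediate
12 | methyl 6-bromo-4-methoxy-7-oxo-6,7-dihydro-5H-cyclopenta[b]pyridine-2-carboxylate (racemic) | COC(=O)c1cc(OC)c2c(n1)C(=O)C(Br)C2 | intermediate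
13 | methyl 6-bromo-7-(tert-butyldimethylsilyloxy)-4-methoxy-5H-cyclopenta[b]pyridine-2-carboxylate | COC(=O)c1cc(OC)c2c(n1)C(O[Si](C)(C)C(C)(C)C)=C(Br)C2 | intermediate
14 | bromoform | BrC(Br)Br | starting material
15 | chloro(phenyl)mercury | Cl[Hg]c1ccccc1 | starting material
16 | phenyl(tribromomethyl)mercury | BrC(Br)(Br)[Hg]c1ccccc1 | intermediate
17 | methyl 6-bromo-6,7-(dibromomethano)-7-(tert-butyldimethylsilyloxy)-4-methoxy-6,7-dihydro-5H-cyclopenta[b]pyridine-2-carboxylate (cis-fused, racemic, one enantiomer drawn, not isolated) | COC(=O)c1cc(OC)c2c(n1)[C@]1(O[Si](C)(C)C(C)(C)C)C(Br)(Br)[C@]1(Br)C2 | intermediate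
18 | methyl 6,7-dibromo-8-(tert-butyldimethylsilyloxy)-4-methoxyquinoline-2-carboxylate (not isolated) | COC(=O)c1cc(OC)c2cc(Br)c(Br)c(O[Si](C)(C)C(C)(C)C)c2n1 | intermediate
19 | methyl 6,7-dibromo-8-hydroxy-4-methoxyquinoline-2-carboxylate | COC(=O)c1cc(OC)c2cc(Br)c(Br)c(O)c2n1 | intermediate
20 | methyl 6,7-dibromo-4,8-dimethoxyquinoline-2-carboxylate | COC(=O)c1cc(OC)c2cc(Br)c(Br)c(OC)c2n1 | intermediate
21 | 6,7-dibromo-8-methoxy-4-oxo-1,4-dihydroquinoline-2-carboxylic acid | COc1c(Br)c(Br)cc2c(=O)cc(C(=O)O)[nH]c12 | target

**Step count**
- Total steps: 13 (12 in the main line plus the preparation of 16).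
- Longest linear sequence: 12 steps (1–9 and 11–13) from chelidamic acid.

**Steps most likely to fail**

1. **Step 11 (bears the label).**
   - **Risk:** carbene transfer to the bromine-bearing, pyridine-conjugated enol ether may be too slow. The carbene would then be lost to dimerisation, C–H insertion or attack at N1, while the enol ether is slowly desilylated by the acid released. A prototropic shift of the double bond to C5=C6 would not change the constitution, because a CBr unit inserted on either side of the C6–Br carbon gives the same H, Br, Br, O sequence.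
   - **Fallback (from 11, back at 20):** the C6 bromine is moved from before to after the ring expansion. The carbene then meets an enol ether with an unsubstituted beta carbon, which is the documented case. C6 is brominated later under the direction of a temporary amino group at C5.
   - TBSOTf/Et3N converts 11 into methyl 7-(tert-butyldimethylsilyloxy)-4-methoxy-5H-cyclopenta[b]pyridine-2-carboxylate F1.
   - Carbene transfer from 16 under the conditions of step 11 leads through the dibromocyclopropane adduct F2 and methyl 7-bromo-8-(tert-butyldimethylsilyloxy)-4-methoxyquinoline-2-carboxylate F3. After fluoride it gives methyl 7-bromo-8-hydroxy-4-methoxyquinoline-2-carboxylate F4.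
   - MeI/K2CO3 gives methyl 7-bromo-4,8-dimethoxyquinoline-2-carboxylate F5.
   - HNO3/H2SO4 at 0 °C nitrates the position para to the 8-methoxy group to give methyl 7-bromo-4,8-dimethoxy-5-nitroquinoline-2-carboxylate F6.
   - Fe powder/NH4Cl in aqueous EtOH reduces it to methyl 5-amino-7-bromo-4,8-dimethoxyquinoline-2-carboxylate F7.
   - NBS in MeCN at 0 °C brominates the only free position ortho to the amine (C6; the para position C8 is occupied) to give methyl 5-amino-6,7-dibromo-4,8-dimethoxyquinoline-2-carboxylate F8.
   - t-BuONO in THF at 60 °C (reductive dediazoniation) removes the amino group and gives 20.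

2. **Step 3.**
   - **Risk:** metalation may be incomplete, or the arylmagnesium species may add to an ester of unreacted diester (self-condensation) before iodine is added.
   - **Fallback (from 2, back at 5):** electrophilic iodination at the activated pyridinol stage replaces deprotonation. NIS (1.0 equiv) in MeCN should give dimethyl 4-hydroxy-3-iodopyridine-2,6-dicarboxylate F9, with the stoichiometry limiting a second iodination. O-methylation with MeI/K2CO3 in DMF then gives 5.

3. **Step 4.**
   - **Risk:** migratory insertion at the arylpalladium centre flanked by two ortho groups may be slow, so that hydrodeiodination and catalyst decay take over.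
   - **Fallback (from 5, back at 8):** an sp2–sp3 Negishi coupling replaces the Heck reaction and the hydrogenation. Purchased tert-butyl 3-bromopropanoate with Zn dust and LiCl in THF gives (3-tert-butoxy-3-oxopropyl)zinc bromide F10. This couples with 5 (Pd(OAc)2, SPhos, THF, 50 °C) to give 8 directly.

**Further compounds**
F1 | step 11 | methyl 7-(tert-butyldimethylsilyloxy)-4-methoxy-5H-cyclopenta[b]pyridine-2-carboxylate | COC(=O)c1cc(OC)c2c(n1)C(O[Si](C)(C)C(C)(C)C)=CC2
F2 | step 11 | methyl 6,7-(dibromomethano)-7-(tert-butyldimethylsilyloxy)-4-methoxy-6,7-dihydro-5H-cyclopenta[b]pyridine-2-carboxylate (cis-fused, racemic, one enantiomer drawn) | COC(=O)c1cc(OC)c2c(n1)[C@]1(O[Si](C)(C)C(C)(C)C)C(Br)(Br)[C@@H]1C2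
F3 | step 11 | methyl 7-bromo-8-(tert-butyldimethylsilyloxy)-4-methoxyquinoline-2-carboxylate | COC(=O)c1cc(OC)c2ccc(Br)c(O[Si](C)(C)C(C)(C)C)c2n1
F4 | step 11 | methyl 7-bromo-8-hydroxy-4-methoxyquinoline-2-carboxylate | COC(=O)c1cc(OC)c2ccc(Br)c(O)c2n1
F5 | step 11 | methyl 7-bromo-4,8-dimethoxyquinoline-2-carboxylate | COC(=O)c1cc(OC)c2ccc(Br)c(OC)c2n1
F6 | step 11 | methyl 7-bromo-4,8-dimethoxy-5-nitroquinoline-2-carboxylate | COC(=O)c1cc(OC)c2c([N+](=O)[O-])cc(Br)c(OC)c2n1
F7 | step 11 | methyl 5-amino-7-bromo-4,8-dimethoxyquinoline-2-carboxylate | COC(=O)c1cc(OC)c2c(N)cc(Br)c(OC)c2n1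
F8 | step 11 | methyl 5-amino-6,7-dibromo-4,8-dimethoxyquinoline-2-carboxylate | COC(=O)c1cc(OC)c2c(N)c(Br)c(Br)c(OC)c2n1
F9 | step 3 | dimethyl 4-hydroxy-3-iodopyridine-2,6-dicarboxylate | COC(=O)c1cc(O)c(I)c(C(=O)OC)n1
F10 | step 4 | (3-tert-butoxy-3-oxopropyl)zinc bromide | CC(C)(C)OC(=O)CC[Zn]Br
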